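**Plan**

- Labels: the tetralin is numbered C1–C8a (C1 carries ring B, C4 is the CH2, ring C is the benzo ring, ring D the saturated ring); ring A, C7' (carbinol) and C8' (aryloxy carbon) belong to the side chain.
- Cuts, in retrosynthetic order: the C8'–O(ring B) ether; then C1–C8a and C4–C4a of ring D; then the four-membered ring of a cyclobutanone into an aryl keteniminium ion and (E)-but-2-ene.
- Enabling feature: benzylic C1 and methylene C4 sit on the adjacent ring C carbons C8a and C4a, so C1–C4 can arrive as an all-trans cyclobutanone (C4 as carbonyl) and ring C, as an ortho-bromoaryl Grignard reagent, can be inserted into its C1–C4 bond.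
- Forward: four-membered ring by [2+2]; ring D by carbonyl addition and palladium-catalysed C–C cleavage/arylation; deoxygenation at C4; debenzylation of ring B; Mitsunobu union with the side-chain alcohol; global desilylation.
- Stereochemistry: C2 from a twofold-symmetric pyrrolidine auxiliary in the [2+2]; C1 and C3 are enolisable in the cyclobutanone and settle all-trans, C1 then being carried over with retention; C8' from ethyl (S)-lactate with Mitsunobu inversion; C7' from chelation-controlled aryl addition.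

Key step: step 5

Assumption: the (2R,5R)-auxiliary is taken to steer the cycloaddition to the (3S,4S) ring carbons of the cyclobutanone; if the sense of induction proves opposite, the (2S,5S)-amine is used with no other change.

Remark: atom labels in the Why lines are those of the target; compound names carry their own locants.

**Step 1**
Reactants: 1 2-[4-(benzyloxy)-3-methoxyphenyl]acetic acid; 2 (2R,5R)-2,5-dimethylpyrrolidine
Product: 4 2-[4-(benzyloxy)-3-methoxyphenyl]-1-[(2R,5R)-2,5-dimethylpyrrolidin-1-yl]ethan-1-one, via acid chloride 3 (not isolated)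
Conditions: (COCl)2, DMF (cat.), CH2Cl2, 0 °C → rt; then 2, Et3N, CH2Cl2, 0 °C → rt
Reagents that add atoms: none
Why: Amide formation through the acyl chloride acylates the hindered secondary amine reliably where carbodiimide couplings would be slow, and no stereocentre is formed or touched.

**Step 2**
Reactants: 4 2-[4-(benzyloxy)-3-methoxyphenyl]-1-[(2R,5R)-2,5-dimethylpyrrolidin-1-yl]ethan-1-one; 5 (E)-but-2-ene
Product: 8 (2S,3S,4S)-2-[4-(benzyloxy)-3-methoxyphenyl]-3,4-dimethylcyclobutan-1-one (all-trans), via keteniminium triflate 6 (not isolated), via cyclobutaniminium triflate 7 (not isolated)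
Conditions: Tf2O, 2,4,6-collidine, 5 (excess), ClCH2CH2Cl, sealed tube, −20 → 45 °C; then H2O, rt; then DBU (cat.), CH2Cl2, rt
Reagents that add atoms: water, O
Why: Keteniminium–alkene [2+2] cycloaddition: O-triflation of the amide and loss of a proton give the aryl keteniminium ion, which adds across the alkene suprafacially so that the E geometry becomes the trans relationship of the two methyl groups, while the twofold-symmetric pyrrolidine differentiates the enantiotopic faces of the butene and so sets the carbon that becomes C2 (the only centre of 8 that cannot epimerise); hydrolysis of the iminium salt and base equilibration of the two enolisable α-carbons (future C1 and C3) then place the aryl group and the second methyl group trans to it.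

**Step 3**
Reactants: 9 4-iodo-2-methoxyphenol
Product: 10 (4-iodo-2-methoxyphenoxy)tri(propan-2-yl)silane
Conditions: i-Pr3SiCl, imidazole, DMF, rt
Reagents that add atoms: chlorotri(propan-2-yl)silane, CC(C)[Si](Cl)(C(C)C)C(C)C
Why: Silyl ether formation gives a bulky aryl silyl ether that should survive the Grignard, palladium, acid and hydrogenolysis steps and fall only to fluoride at the end.

**Step 4**
Reactants: 10 (4-iodo-2-methoxyphenoxy)tri(propan-2-yl)silane
Product: 11 (5-bromo-4-iodo-2-methoxyphenoxy)tri(propan-2-yl)silane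
Conditions: NBS, MeCN, 0 °C → rt
Reagents that add atoms: N-bromosuccinimide, O=C1CCC(=O)N1Br
Why: Electrophilic aromatic bromination should go para to the methoxy group, the strongest free director, because the position para to the silyloxy group is held by iodine and the position between methoxy and iodine is crowded.

**Step 5**
Reactants: 11 (5-bromo-4-iodo-2-methoxyphenoxy)tri(propan-2-yl)silane; 8 (2S,3S,4S)-2-[4-(benzyloxy)-3-methoxyphenyl]-3,4-dimethylcyclobutan-1-one
Product: 14 (2S,3R,4S)-4-[4-(benzyloxy)-3-methoxyphenyl]-7-methoxy-2,3-dimethyl-6-(triisopropylsilyloxy)-3,4-dihydronaphthalen-1(2H)-one, via aryl Grignard reagent 12 (not isolated), via magnesium cyclobutanolate 13 (not isolated)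
Conditions: 11, i-PrMgCl·LiCl, THF, −30 °C; then 8, −30 → 0 °C; THF exchanged for toluene under reduced pressure; Pd(OAc)2 (5 mol %), P(t-Bu)3 (10 mol %), 90 °C
Reagents that add atoms: none
Why: Proposed new method: iodine–magnesium exchange (C–I before C–Br) gives the ortho-bromoaryl Grignard reagent, which adds to the strained carbonyl of 8 to form C4–C4a; zerovalent palladium then inserts into the C–Br bond, the chloromagnesium alkoxide is handed to divalent palladium to give a spiro five-membered oxapalladacycle, and strain-releasing β-carbon elimination cleaves C1–C4 to a seven-membered aryl(benzyl)palladacycle. C(sp3)–C(sp2) reductive elimination from this palladacycle forms C1–C8a and closes ring D, so the six-membered ring arises by formal insertion of the C4a–C8a arene unit into the C1–C4 bond, a [4+2] annulation by expansion of the four-membered ring. The closest known reactions are the palladium-catalysed ring-opening arylation of tertiary cyclobutanols with aryl bromides through β-carbon elimination and the nickel-catalysed insertion of alkynes into cyclobutanones through a spiro oxanickelacycle; the one-pot, tethered form with the aryl bromide on the carbinol carbon is untested. No stereocentre is created in the product: the carbinol centre of 13 is transient, C2 and C3 are untouched, and C1 is carried over with retention because β-carbon elimination and reductive elimination both proceed with retention at carbon. The step needs cleavage of C1–C4 and not C3–C4, which the benzylic (η3-stabilised) palladium alkyl formed at C1 should secure, and reductive elimination faster than β-hydride elimination towards C2, which the bulky P(t-Bu)3 and the cyclic η3-benzyl binding should favour. Which ring C oxygen ends para to C4a is fixed beforehand by iodine standing para to the silyloxy group and bromine para to the methoxy group in 11.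

**Step 6**
Reactants: 14 (2S,3R,4S)-4-[4-(benzyloxy)-3-methoxyphenyl]-7-methoxy-2,3-dimethyl-6-(triisopropylsilyloxy)-3,4-dihydronaphthalen-1(2H)-one
Product: 15 (1S,2S,3R)-1-[4-(benzyloxy)-3-methoxyphenyl]-6-methoxy-2,3-dimethyl-7-(triisopropylsilyloxy)-1,2,3,4-tetrahydronaphthalene
Conditions: Et3SiH, CF3CO2H, CH2Cl2, 0 °C → rt
Reagents that add atoms: none
Why: Ionic hydrogenation of the aryl ketone (protonation, hydride transfer, ionisation to a benzylic cation stabilised by the para-silyloxy group, second hydride transfer) should give the C4 methylene without touching C1–C3 or the silyl ether, and any loss of the ring B benzyl group would only anticipate the next step.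

**Step 7**
Reactants: 15 (1S,2S,3R)-1-[4-(benzyloxy)-3-methoxyphenyl]-6-methoxy-2,3-dimethyl-7-(triisopropylsilyloxy)-1,2,3,4-tetrahydronaphthalene
Product: 16 2-methoxy-4-[(1S,2S,3R)-6-methoxy-2,3-dimethyl-7-(triisopropylsilyloxy)-1,2,3,4-tetrahydronaphthalen-1-yl]phenol
Conditions: H2 (1 atm), Pd/C, EtOAc, rt
Reagents that add atoms: none
Why: Hydrogenolysis of the aryl benzyl ether frees the ring B phenol while the silyl ether and the three stereocentres are inert.

**Step 8**
Reactants: 17 4-bromo-2-methoxyphenol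
Product: 18 (4-bromo-2-methoxyphenoxy)(tert-butyl)dimethylsilane
Conditions: t-BuMe2SiCl, imidazole, DMF, rt
Reagents that add atoms: tert-butyl(chloro)dimethylsilane, CC(C)(C)[Si](C)(C)Cl
Why: Silyl ether formation masks the ring A phenol for the Grignard and Mitsunobu steps with a group that leaves in the final fluoride step.

**Step 9**
Reactants: 19 ethyl (2S)-2-(benzyloxy)propanoate
Product: 20 (2S)-2-(benzyloxy)propanal
Conditions: i-Bu2AlH, CH2Cl2, −78 °C
Reagents that add atoms: none
Why: Partial ester reduction stops at the tetrahedral aluminium hemiacetal at −78 °C, which should release the aldehyde on work-up without loss of the α-stereocentre.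

**Step 10**
Reactants: 18 (4-bromo-2-methoxyphenoxy)(tert-butyl)dimethylsilane; 20 (2S)-2-(benzyloxy)propanal
Product: 22 (1S,2S)-2-(benzyloxy)-1-[4-(tert-butyldimethylsilyloxy)-3-methoxyphenyl]propan-1-ol, via aryl Grignard reagent 21 (not isolated)
Conditions: 18, Mg, THF, 40 °C; then 20, MgBr2·OEt2, CH2Cl2, −78 °C
Reagents that add atoms: none
Why: Chelation-controlled Grignard addition (Cram chelate model): magnesium bridges the aldehyde and benzyloxy oxygens and the aryl group attacks the face opposite the methyl group, which should set C7' as S (syn, threo) next to the lactate-derived C8'.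

**Step 11**
Reactants: 22 (1S,2S)-2-(benzyloxy)-1-[4-(tert-butyldimethylsilyloxy)-3-methoxyphenyl]propan-1-ol
Product: 23 (1S,2S)-2-(benzyloxy)-1-(tert-butyldimethylsilyloxy)-1-[4-(tert-butyldimethylsilyloxy)-3-methoxyphenyl]propane
Conditions: t-BuMe2SiOTf, 2,6-lutidine, CH2Cl2, −78 → 0 °C
Reagents that add atoms: tert-butyldimethylsilyl trifluoromethanesulfonate, CC(C)(C)[Si](C)(C)OS(=O)(=O)C(F)(F)F
Why: Silyl ether formation with the silyl triflate and a hindered base should protect the benzylic alcohol at low temperature without ionising it.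

**Step 12**
Reactants: 23 (1S,2S)-2-(benzyloxy)-1-(tert-butyldimethylsilyloxy)-1-[4-(tert-butyldimethylsilyloxy)-3-methoxyphenyl]propane
Product: 24 (1S,2S)-1-(tert-butyldimethylsilyloxy)-1-[4-(tert-butyldimethylsilyloxy)-3-methoxyphenyl]propan-2-ol
Conditions: H2 (1 atm), Pd/C, EtOAc, rt
Reagents that add atoms: none
Why: Hydrogenolysis of the alkyl benzyl ether in a neutral solvent should free the C8' hydroxyl while the two silyl ethers, including the hindered benzylic one, stay in place.

**Step 13**
Reactants: 16 2-methoxy-4-[(1S,2S,3R)-6-methoxy-2,3-dimethyl-7-(triisopropylsilyloxy)-1,2,3,4-tetrahydronaphthalen-1-yl]phenol; 24 (1S,2S)-1-(tert-butyldimethylsilyloxy)-1-[4-(tert-butyldimethylsilyloxy)-3-methoxyphenyl]propan-2-ol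
Product: 25 (1S,2R)-1-(tert-butyldimethylsilyloxy)-1-[4-(tert-butyldimethylsilyloxy)-3-methoxyphenyl]-2-{2-methoxy-4-[(1S,2S,3R)-6-methoxy-2,3-dimethyl-7-(triisopropylsilyloxy)-1,2,3,4-tetrahydronaphthalen-1-yl]phenoxy}propane
Conditions: PPh3, DIAD, toluene, 0 °C → rt
Reagents that add atoms: none
Why: Mitsunobu etherification: the phenol displaces the oxyphosphonium group at C8' in an SN2 process with inversion, which should turn the (1S,2S) threo alcohol into the (1S,2R) erythro aryl ether while the protected C7' is unchanged.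

**Step 14**
Reactants: 25 (1S,2R)-1-(tert-butyldimethylsilyloxy)-1-[4-(tert-butyldimethylsilyloxy)-3-methoxyphenyl]-2-{2-methoxy-4-[(1S,2S,3R)-6-methoxy-2,3-dimethyl-7-(triisopropylsilyloxy)-1,2,3,4-tetrahydronaphthalen-1-yl]phenoxy}propane
Product: 26 (1S,2R)-1-(4-hydroxy-3-methoxyphenyl)-2-{4-[(1S,2S,3R)-7-hydroxy-6-methoxy-2,3-dimethyl-1,2,3,4-tetrahydronaphthalen-1-yl]-2-methoxyphenoxy}propan-1-ol (CID53359464)
Conditions: Bu4NF, AcOH, THF, 0 °C → rt
Reagents that add atoms: none
Why: Fluoride-mediated desilylation of the two aryl silyl ethers and the benzylic silyl ether, buffered with acetic acid so that the phenoxides and the p-hydroxybenzylic alcohol do not meet strong base, should give the target with all five stereocentres intact.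

**Compound list**

1 | 2-[4-(benzyloxy)-3-methoxyphenyl]acetic acid | COc1cc(CC(=O)O)ccc1OCc1ccccc1 | starting material
2 | (2R,5R)-2,5-dimethylpyrrolidine | C[C@@H]1CC[C@@H](C)N1 | starting material
3 | 2-[4-(benzyloxy)-3-methoxyphenyl]acetyl chloride (not isolated) | COc1cc(CC(=O)Cl)ccc1OCc1ccccc1 | intermediate
4 | 2-[4-(benzyloxy)-3-methoxyphenyl]-1-[(2R,5R)-2,5-dimethylpyrrolidin-1-yl]ethan-1-one | COc1cc(CC(=O)N2[C@H](C)CC[C@H]2C)ccc1OCc1ccccc1 | intermediate
5 | (E)-but-2-ene | C/C=C/C | starting material
6 | (2R,5R)-1-{2-[4-(benzyloxy)-3-methoxyphenyl]ethenylidene}-2,5-dimethylpyrrolidin-1-ium trifluoromethanesulfonate (not isolated) | COc1cc(C=C=[N+]2[C@H](C)CC[C@H]2C)ccc1OCc1ccccc1.[O-]S(=O)(=O)C(F)(F)F | intermediate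
7 | (2R,5R)-1-{(3S,4S)-2-[4-(benzyloxy)-3-methoxyphenyl]-3,4-dimethylcyclobutylidene}-2,5-dimethylpyrrolidin-1-ium trifluoromethanesulfonate, aryl-bearing ring carbon not yet fixed (not isolated) | COc1cc(C2C(=[N+]3[C@H](C)CC[C@H]3C)[C@@H](C)[C@@H]2C)ccc1OCc1ccccc1.[O-]S(=O)(=O)C(F)(F)F | intermediate
8 | (2S,3S,4S)-2-[4-(benzyloxy)-3-methoxyphenyl]-3,4-dimethylcyclobutan-1-one (all-trans) | COc1cc([C@H]2C(=O)[C@@H](C)[C@@H]2C)ccc1OCc1ccccc1 | intermediate
9 | 4-iodo-2-methoxyphenol | COc1cc(I)ccc1O | starting material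
10 | (4-iodo-2-methoxyphenoxy)tri(propan-2-yl)silane | COc1cc(I)ccc1O[Si](C(C)C)(C(C)C)C(C)C | intermediate
11 | (5-bromo-4-iodo-2-methoxyphenoxy)tri(propan-2-yl)silane | COc1cc(I)c(Br)cc1O[Si](C(C)C)(C(C)C)C(C)C | intermediate
12 | [2-bromo-5-methoxy-4-(triisopropylsilyloxy)phenyl]magnesium chloride (not isolated) | COc1cc([Mg]Cl)c(Br)cc1O[Si](C(C)C)(C(C)C)C(C)C | intermediate
13 | chloromagnesium (1S,2S,3S,4S)-2-[4-(benzyloxy)-3-methoxyphenyl]-1-[2-bromo-5-methoxy-4-(triisopropylsilyloxy)phenyl]-3,4-dimethylcyclobutan-1-olate, new aryl group anti to the flanking aryl and methyl groups (not isolated) | COc1cc([C@H]2[C@](O[Mg]Cl)(c3cc(OC)c(O[Si](C(C)C)(C(C)C)C(C)C)cc3Br)[C@@H](C)[C@@H]2C)ccc1OCc1ccccc1 | intermediate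
14 | (2S,3R,4S)-4-[4-(benzyloxy)-3-methoxyphenyl]-7-methoxy-2,3-dimethyl-6-(triisopropylsilyloxy)-3,4-dihydronaphthalen-1(2H)-one | COc1cc([C@H]2c3cc(O[Si](C(C)C)(C(C)C)C(C)C)c(OC)cc3C(=O)[C@@H](C)[C@@H]2C)ccc1OCc1ccccc1 | intermediate
15 | (1S,2S,3R)-1-[4-(benzyloxy)-3-methoxyphenyl]-6-methoxy-2,3-dimethyl-7-(triisopropylsilyloxy)-1,2,3,4-tetrahydronaphthalene | COc1cc([C@H]2c3cc(O[Si](C(C)C)(C(C)C)C(C)C)c(OC)cc3C[C@@H](C)[C@@H]2C)ccc1OCc1ccccc1 | intermediate
16 | 2-methoxy-4-[(1S,2S,3R)-6-methoxy-2,3-dimethyl-7-(triisopropylsilyloxy)-1,2,3,4-tetrahydronaphthalen-1-yl]phenol | COc1cc([C@H]2c3cc(O[Si](C(C)C)(C(C)C)C(C)C)c(OC)cc3C[C@@H](C)[C@@H]2C)ccc1O | intermediate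
17 | 4-bromo-2-methoxyphenol | COc1cc(Br)ccc1O | starting material
18 | (4-bromo-2-methoxyphenoxy)(tert-butyl)dimethylsilane | COc1cc(Br)ccc1O[Si](C)(C)C(C)(C)C | intermediate
19 | ethyl (2S)-2-(benzyloxy)propanoate | C[C@H](OCc1ccccc1)C(=O)OCC | starting material
20 | (2S)-2-(benzyloxy)propanal | C[C@H](OCc1ccccc1)C=O | intermediate
21 | [4-(tert-butyldimethylsilyloxy)-3-methoxyphenyl]magnesium bromide (not isolated) | COc1cc([Mg]Br)ccc1O[Si](C)(C)C(C)(C)C | intermediate
22 | (1S,2S)-2-(benzyloxy)-1-[4-(tert-butyldimethylsilyloxy)-3-methoxyphenyl]propan-1-ol | C[C@H](OCc1ccccc1)[C@@H](O)c1ccc(O[Si](C)(C)C(C)(C)C)c(OC)c1 | intermediate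
23 | (1S,2S)-2-(benzyloxy)-1-(tert-butyldimethylsilyloxy)-1-[4-(tert-butyldimethylsilyloxy)-3-methoxyphenyl]propane | C[C@H](OCc1ccccc1)[C@@H](O[Si](C)(C)C(C)(C)C)c1ccc(O[Si](C)(C)C(C)(C)C)c(OC)c1 | intermediate
24 | (1S,2S)-1-(tert-butyldimethylsilyloxy)-1-[4-(tert-butyldimethylsilyloxy)-3-methoxyphenyl]propan-2-ol | C[C@H](O)[C@@H](O[Si](C)(C)C(C)(C)C)c1ccc(O[Si](C)(C)C(C)(C)C)c(OC)c1 | intermediate
25 | (1S,2R)-1-(tert-butyldimethylsilyloxy)-1-[4-(tert-butyldimethylsilyloxy)-3-methoxyphenyl]-2-{2-methoxy-4-[(1S,2S,3R)-6-methoxy-2,3-dimethyl-7-(triisopropylsilyloxy)-1,2,3,4-tetrahydronaphthalen-1-yl]phenoxy}propane | COc1cc([C@H](O[Si](C)(C)C(C)(C)C)[C@@H](C)Oc2ccc([C@H]3c4cc(O[Si](C(C)C)(C(C)C)C(C)C)c(OC)cc4C[C@@H](C)[C@@H]3C)cc2OC)ccc1O[Si](C)(C)C(C)(C)C | intermediate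
26 | (1S,2R)-1-(4-hydroxy-3-methoxyphenyl)-2-{4-[(1S,2S,3R)-7-hydroxy-6-methoxy-2,3-dimethyl-1,2,3,4-tetrahydronaphthalen-1-yl]-2-methoxyphenoxy}propan-1-ol | COc1cc([C@H](O)[C@@H](C)Oc2ccc([C@H]3c4cc(O)c(OC)cc4C[C@@H](C)[C@@H]3C)cc2OC)ccc1O | target

**Step count and risks**

Total step count: 14. Longest linear sequence: 7 steps (1 → 4 → 8 → 14 → 15 → 16 → 25 → 26; equally long from 9).

Steps most likely to fail:

1. Step 5. The benzylpalladium intermediate may undergo β-hydride elimination towards C2 before C–C reductive elimination. The Grignard reagent may enolise 8 instead of adding. The ring may open at C3–C4 or without stereochemical fidelity at C1. Fallback with known chemistry, setting out from 10 and 8 and returning at 14: iodide 10 is treated with i-PrMgCl·LiCl (THF, −20 °C) to give the bromine-free aryl Grignard reagent F1, which is added to ketone 8 to give, after aqueous work-up, the tertiary cyclobutanol F2. The known silver-catalysed oxidative ring expansion of 1-arylcyclobutanols to 1-tetralones (AgNO3 cat., K2S2O8, CH2Cl2/H2O, rt) then forms the alkoxy radical. β-Scission towards benzylic C1 and cyclisation of the resulting benzylic radical (or, after oxidation, cation) onto the ring C position para to the methoxy group should give tetralone 14. C1 would then be set in the cyclisation, trans to the C2 methyl group, instead of being carried over.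

2. Step 2. The auxiliary may discriminate the two faces of the unactivated butene only weakly, so that the carbon that becomes C2 is formed with low enantiomeric purity. Fallback, setting out from 1 and returning at 8: the acid chloride 3 is coupled with pyrrolidine (Et3N, CH2Cl2) to the achiral pyrrolidine amide F3. The same cycloaddition conditions lead through the keteniminium triflate F4 and the racemic cyclobutaniminium triflate F5 to the racemic all-trans ketone, that is 8 together with its (2R,3R,4R)-enantiomer F6. The two are separated by preparative chromatography on a chiral stationary phase, so that enantiopurity comes from resolution and not from induction, and 8 enters step 5 as before.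

3. Step 13. The activated secondary alcohol next to the bulky silyloxy-bearing carbon may eliminate (E2) or react too slowly in the SN2 displacement. Fallback, setting out from 16 and returning at 25: phenol 16 undergoes the Mitsunobu reaction with ethyl (S)-lactate (PPh3, DIAD), an unhindered and well-behaved partner, to give with inversion the ethyl (2R)-2-aryloxypropanoate F7. Me(MeO)NH·HCl and i-PrMgCl convert it into the Weinreb amide F8. Grignard reagent 21 then gives the aryl ketone F9. Chelation-controlled reduction with Zn(BH4)2 (Et2O, −20 °C) should give the erythro (1S,2R)-alcohol F10, and t-BuMe2SiOTf with 2,6-lutidine silylates it to 25.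

**Further compounds**

F1 | step 5 | [3-methoxy-4-(triisopropylsilyloxy)phenyl]magnesium chloride | COc1cc([Mg]Cl)ccc1O[Si](C(C)C)(C(C)C)C(C)C
F2 | step 5 | (1S,2S,3S,4S)-2-[4-(benzyloxy)-3-methoxyphenyl]-1-[3-methoxy-4-(triisopropylsilyloxy)phenyl]-3,4-dimethylcyclobutan-1-ol | COc1cc([C@H]2[C@](O)(c3ccc(O[Si](C(C)C)(C(C)C)C(C)C)c(OC)c3)[C@@H](C)[C@@H]2C)ccc1OCc1ccccc1
F3 | step 2 | 2-[4-(benzyloxy)-3-methoxyphenyl]-1-(pyrrolidin-1-yl)ethan-1-one | COc1cc(CC(=O)N2CCCC2)ccc1OCc1ccccc1
F4 | step 2 | 1-{2-[4-(benzyloxy)-3-methoxyphenyl]ethenylidene}pyrrolidin-1-ium trifluoromethanesulfonate | COc1cc(C=C=[N+]2CCCC2)ccc1OCc1ccccc1.[O-]S(=O)(=O)C(F)(F)F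
F5 | step 2 | racemic 1-{2-[4-(benzyloxy)-3-methoxyphenyl]-trans-3,4-dimethylcyclobutylidene}pyrrolidin-1-ium trifluoromethanesulfonate (the (3S,4S) enantiomer drawn) | COc1cc(C2C(=[N+]3CCCC3)[C@@H](C)[C@@H]2C)ccc1OCc1ccccc1.[O-]S(=O)(=O)C(F)(F)F
F6 | step 2 | (2R,3R,4R)-2-[4-(benzyloxy)-3-methoxyphenyl]-3,4-dimethylcyclobutan-1-one | COc1cc([C@@H]2C(=O)[C@H](C)[C@H]2C)ccc1OCc1ccccc1
F7 | step 13 | ethyl (2R)-2-{2-methoxy-4-[(1S,2S,3R)-6-methoxy-2,3-dimethyl-7-(triisopropylsilyloxy)-1,2,3,4-tetrahydronaphthalen-1-yl]phenoxy}propanoate | CCOC(=O)[C@@H](C)Oc1ccc([C@H]2c3cc(O[Si](C(C)C)(C(C)C)C(C)C)c(OC)cc3C[C@@H](C)[C@@H]2C)cc1OC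
F8 | step 13 | (2R)-N-methoxy-2-{2-methoxy-4-[(1S,2S,3R)-6-methoxy-2,3-dimethyl-7-(triisopropylsilyloxy)-1,2,3,4-tetrahydronaphthalen-1-yl]phenoxy}-N-methylpropanamide | CON(C)C(=O)[C@@H](C)Oc1ccc([C@H]2c3cc(O[Si](C(C)C)(C(C)C)C(C)C)c(OC)cc3C[C@@H](C)[C@@H]2C)cc1OC
F9 | step 13 | (2R)-1-[4-(tert-butyldimethylsilyloxy)-3-methoxyphenyl]-2-{2-methoxy-4-[(1S,2S,3R)-6-methoxy-2,3-dimethyl-7-(triisopropylsilyloxy)-1,2,3,4-tetrahydronaphthalen-1-yl]phenoxy}propan-1-one | COc1cc(C(=O)[C@@H](C)Oc2ccc([C@H]3c4cc(O[Si](C(C)C)(C(C)C)C(C)C)c(OC)cc4C[C@@H](C)[C@@H]3C)cc2OC)ccc1O[Si](C)(C)C(C)(C)C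
F10 | step 13 | (1S,2R)-1-[4-(tert-butyldimethylsilyloxy)-3-methoxyphenyl]-2-{2-methoxy-4-[(1S,2S,3R)-6-methoxy-2,3-dimethyl-7-(triisopropylsilyloxy)-1,2,3,4-tetrahydronaphthalen-1-yl]phenoxy}propan-1-ol | COc1cc([C@H](O)[C@@H](C)Oc2ccc([C@H]3c4cc(O[Si](C(C)C)(C(C)C)C(C)C)c(OC)cc4C[C@@H](C)[C@@H]3C)cc2OC)ccc1O[Si](C)(C)C(C)(C)C
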